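I started from the time of reading, 1.0 h, and asked what the earlier runs would have to show for noon to draw level with winter.

the same everywhere: D 2 mol%
- epsilon: X 0.41 M (in portions, 2); Z 0.85 equiv; run made earlier; portions every 12 min
- gamma: X 0.41 M (in portions, 2); Z 1.6 equiv; run made earlier; portions every 12 min
- winter: X 0.41 M; Z 2.20 equiv; everything together at the start; time 1.0 h
- noon: X 0.41 M (in portions, 2); Z 1.10 equiv; the portions of X follow each other after 12 min, the first at the start; time 1.0 h

| run | time / min | L / % | X / % |
|---|---|---|---|
| epsilon | 6.00 | 13.1 | 35.6 |
| epsilon | 12.0 | 23.2 | 24.5 |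
| epsilon | 20.0 | 35.3 | 62.9 |
| epsilon | 25.0 | 41.0 | 57.3 |
| epsilon | 30.0 | 45.5 | 51.5 |
| gamma | 6.00 | 20.5 | 27.6 |
| gamma | 12.0 | 35.7 | 13.1 |
| gamma | 20.0 | 56.9 | 40.7 |
| gamma | 25.0 | 67.6 | 30.2 |
| gamma | 30.0 | 76.4 | 22.0 |

(readings scatter by 0.3 percentage points)

- the winner by amount of L, in percent of the X charged; "neither" if no more than 2 percentage points parts them (winter / noon / neither)
- how much L is there at the end, in percent of the X charged: winter
- how much L is there at the end, in percent of the X charged: noon

In gamma the second portion took X from 13.1% to 40.7%. After it, gamma's L came in more slowly than before it. Gamma held more Z than epsilon, and at 30.0 min its L read 76.4% against 45.5% in epsilon. So I followed Z. Counting each L as one Z used, gamma at 30.0 min gave 0.0216 min⁻¹ and epsilon 0.0255 min⁻¹. I took their mean, 0.0236 min⁻¹, as my Z constant, the share of the remaining Z used per minute, a pseudo-first-order constant.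

My zero was a flask that just spends one equivalent of Z within the hour, since two flasks that both clear stand level. That takes a constant of 0.0101 min⁻¹ for winter and 0.0400 min⁻¹ for noon. The opposite outcome therefore needed the runs to read 0.0400 min⁻¹. They read less, by a factor of 1.69. Winter's need lay below the reading. Noon shares its X charge, loading and portions with both runs, so my reckoning gave noon 83.3%. Winter is loaded at once, unlike the runs, so the same constant, which put one equivalent spent at about 25.7 min, gave only a looser estimate there.

The forecast said winter: 97.5% (94% to 99.5%) for winter and 80% (74% to 86%) for noon, holding the rate “close to first order in Z and nearly zero order in X unless X is low”. My noon figure stood above its own.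

The flasks gave 98.5% for winter and 81.1% for noon, so winter won. At 1.00 h noon still held X at 16.4% of the charge and Z at 26.1% of its own, so neither charge had run out. The Z constant put noon's Z at 49.3% after 0.500 h, where 47.7% stood.

    Z + J → G (k = 4.10 M⁻¹ min⁻¹)
    X + D → J (k = 54.0 M⁻¹ min⁻¹)
    G ⇌ D + L (K = 0.450 M, k = 37.0 min⁻¹)
    X + J → E (k = 0.0530 M⁻¹ min⁻¹)

The neighbour with noon's recipe but X at 0.10 M is charged with D lower in step, at the same loading, so if the constant follows the D charge it is 0.00575 min⁻¹, which gives L 32.1%. That neighbour gave 36.1%.

All runs were computed with constants of no real substance; scatter was added.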